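The dioxane ring B (O1, C2, C3, O4, C4a, C8a; O1 meta and O4 para to the styryl group; C2 carries catechol ring C, C3 resorcinol ring D) is closed last at O1–C2, by contraction of an eight-membered cyclic carbonate whose carbonyl sits between O1 and the oxygen on C2. The step exploits the para-hydroxyl of ring C, conjugated with C2: when fluoride unmasks it, the carbonate oxygen leaves C2, a para-quinone methide forms, CO2 is lost and the freed O1 phenoxide adds back to C2, trans to the C3 centre. Desilylation, ring contraction and the C2 stereocentre come in one operation from a hexasilylated benzotrioxocinone.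

Key step: step 12

Remark: TIPSO stands for triisopropylsilyloxy, (iPr)3SiO; the target SMILES encodes the trans (2R,3R) isomer (locants as above, styryl group on C7), and the route is planned for that isomer.

Step 1
Reactants: 1 3',4'-dihydroxyacetophenone
Product: 2 1-[3,4-bis(TIPSO)phenyl]ethanone
Conditions: iPr3SiCl (2.4 equiv), imidazole, DMF, rt to 40 °C
Reagents that add atoms: triisopropylsilyl chloride, CC(C)[Si](Cl)(C(C)C)C(C)C
Why: Phenol silylation should cap both catechol hydroxyls as bulky silyl ethers that tolerate the carbonate, hydride and amide bases used later and fall to fluoride in the last step; no stereocentre is formed.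

Step 2
Reactants: 3 5-bromobenzene-1,3-diol
Product: 4 1-bromo-3,5-bis(TIPSO)benzene
Conditions: iPr3SiCl (2.4 equiv), imidazole, DMF, rt
Reagents that add atoms: triisopropylsilyl chloride, CC(C)[Si](Cl)(C(C)C)C(C)C
Why: The same phenol silylation should protect the resorcinol and leave the aryl bromide free for the coupling in step 3.

Step 3
Reactants: 2 1-[3,4-bis(TIPSO)phenyl]ethanone; 4 1-bromo-3,5-bis(TIPSO)benzene
Product: 5 1-[3,4-bis(TIPSO)phenyl]-2-[3,5-bis(TIPSO)phenyl]ethanone
Conditions: Pd2(dba)3 (1.5 mol%), Xantphos (3.6 mol%), K3PO4, toluene, 80 °C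
Reagents that add atoms: none
Why: Palladium-catalysed α-arylation of a ketone enolate (zerovalent palladium with Xantphos, the mild base K3PO4 sparing the aryl silyl ethers) should join the methyl ketone to the aryl bromide, and the more acidic mono-arylated product rests as its enolate, which holds back a second arylation.

Step 4
Reactants: 5 1-[3,4-bis(TIPSO)phenyl]-2-[3,5-bis(TIPSO)phenyl]ethanone
Product: 7 rac-2-bromo-1-[3,4-bis(TIPSO)phenyl]-2-[3,5-bis(TIPSO)phenyl]ethanone, via lithium enolate 6 (not isolated)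
Conditions: LiN(SiMe3)2, THF, −78 °C; then NBS, −78 °C; aq. NH4Cl
Reagents that add atoms: N-bromosuccinimide, O=C1CCC(=O)N1Br
Why: The only enolisable position is deprotonated and the lithium enolate is brominated at low temperature (enolate α-halogenation), which should direct bromine to the α-carbon and not to the electron-rich rings; the new centre is racemic, which is harmless because it is equilibrated in step 10.

Step 5
Reactants: 7 rac-2-bromo-1-[3,4-bis(TIPSO)phenyl]-2-[3,5-bis(TIPSO)phenyl]ethanone; 8 3,4-dihydroxybenzaldehyde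
Product: 9 rac-4-{2-[3,4-bis(TIPSO)phenyl]-1-[3,5-bis(TIPSO)phenyl]-2-oxoethoxy}-3-hydroxybenzaldehyde
Conditions: KHCO3 (1.1 equiv), DMF, 40 °C
Reagents that add atoms: none
Why: Williamson ether synthesis by SN2 displacement at the α-keto benzylic bromide: the hydroxyl para to the formyl group of 8 is the more acidic one and is the phenoxide formed with one equivalent of KHCO3, so the oxygen that becomes O4 is fixed on the carbon bearing ring D while the meta hydroxyl (later O1) stays free; the ether carbon is still racemic.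

Step 6
Reactants: 10 3,5-dihydroxybenzaldehyde
Product: 11 3,5-bis(TIPSO)benzaldehyde
Conditions: iPr3SiCl (2.4 equiv), imidazole, DMF, rt
Reagents that add atoms: triisopropylsilyl chloride, CC(C)[Si](Cl)(C(C)C)C(C)C
Why: Phenol silylation as in step 1 should protect both hydroxyls and leave the aldehyde untouched.

Step 7
Reactants: 11 3,5-bis(TIPSO)benzaldehyde
Product: 12 [3,5-bis(TIPSO)phenyl]methanol
Conditions: NaBH4, MeOH/THF, 0 °C
Reagents that add atoms: none
Why: Borohydride reduction of the aryl aldehyde should give the benzylic alcohol without touching the aryl silyl ethers at 0 °C.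

Step 8
Reactants: 12 [3,5-bis(TIPSO)phenyl]methanol
Product: 13 diethyl [3,5-bis(TIPSO)benzyl]phosphonate
Conditions: ZnI2 (1.5 equiv), P(OEt)3, toluene, reflux
Reagents that add atoms: triethyl phosphite, CCOP(OCC)OCC
Why: ZnI2-promoted direct phosphonylation of a benzylic alcohol with triethyl phosphite (benzylic iodide formed in situ, then a Michaelis–Arbuzov reaction) should give the benzylphosphonate in one step.

Step 9
Reactants: 9 rac-4-{2-[3,4-bis(TIPSO)phenyl]-1-[3,5-bis(TIPSO)phenyl]-2-oxoethoxy}-3-hydroxybenzaldehyde; 13 diethyl [3,5-bis(TIPSO)benzyl]phosphonate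
Product: 14 rac-1-[3,4-bis(TIPSO)phenyl]-2-[3,5-bis(TIPSO)phenyl]-2-{4-[(E)-2-(3,5-bis(TIPSO)phenyl)ethenyl]-2-hydroxyphenoxy}ethanone
Conditions: NaH (3.3 equiv), THF, 0 °C to rt
Reagents that add atoms: none
Why: Horner–Wadsworth–Emmons olefination of the aldehyde by the benzylic phosphonate anion should give the (E)-stilbene under the usual thermodynamic control of the addition–elimination; the extra NaH parks the phenol and the acidic α-position of the hindered aryl ketone as their sodium salts, the ketone itself is not olefinated, and the α-centre returns racemic on quench.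

Step 10
Reactants: 14 rac-1-[3,4-bis(TIPSO)phenyl]-2-[3,5-bis(TIPSO)phenyl]-2-{4-[(E)-2-(3,5-bis(TIPSO)phenyl)ethenyl]-2-hydroxyphenoxy}ethanone
Product: 15 (1R,2R)-1-[3,4-bis(TIPSO)phenyl]-2-[3,5-bis(TIPSO)phenyl]-2-{4-[(E)-2-(3,5-bis(TIPSO)phenyl)ethenyl]-2-hydroxyphenoxy}ethanol
Conditions: RuCl[(S,S)-TsDPEN](p-cymene) (2 mol%), HCO2H/Et3N, EtOAc, 40 °C
Reagents that add atoms: none
Why: Asymmetric transfer hydrogenation under dynamic kinetic resolution: the α-aryloxy-α-aryl ketone racemises through its enol in the amine buffer while the ruthenium hydride of the (S,S)-ligand reduces the matched (R)-ketone from one face, which by analogy with the benzoin to (R,R)-hydrobenzoin reduction should give the (1R,2R)-alcohol (the ligand enantiomer is chosen to deliver 2R); only the aryloxy-bearing centre (later C3) must be fixed here because the carbinol centre (later C2) is re-set in step 12, and stilbene, phenol and silyl ethers are inert to the catalyst.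

Step 11
Reactants: 15 (1R,2R)-1-[3,4-bis(TIPSO)phenyl]-2-[3,5-bis(TIPSO)phenyl]-2-{4-[(E)-2-(3,5-bis(TIPSO)phenyl)ethenyl]-2-hydroxyphenoxy}ethanol
Product: 17 (4R,5R)-4-[3,4-bis(TIPSO)phenyl]-5-[3,5-bis(TIPSO)phenyl]-9-{(E)-2-[3,5-bis(TIPSO)phenyl]ethenyl}-4,5-dihydro-2H-1,3,6-benzotrioxocin-2-one, via aryl imidazole-1-carboxylate 16 (not isolated)
Conditions: CDI (1.05 equiv), CH2Cl2, 0 °C; then DBU (cat.), high dilution, rt
Reagents that add atoms: 1,1'-carbonyldiimidazole, O=C(n1ccnc1)n1ccnc1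
Why: Carbonate formation with CDI: the phenol is acylated first, and base-catalysed attack of the neighbouring secondary alcohol under high dilution should close the eight-membered cyclic carbonate, helped by the ortho-phenylene unit and the two aryl-bearing sp3 carbons that fold the chain; neither stereocentre is touched.

Step 12
Reactants: 17 (4R,5R)-4-[3,4-bis(TIPSO)phenyl]-5-[3,5-bis(TIPSO)phenyl]-9-{(E)-2-[3,5-bis(TIPSO)phenyl]ethenyl}-4,5-dihydro-2H-1,3,6-benzotrioxocin-2-one
Product: 19 cassigarol E, via para-quinone methide 18 (not isolated)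
Conditions: Bu4NF (7 equiv), THF (dilute, degassed), 0 °C to rt; then AcOH
Reagents that add atoms: none
Why: Fluoride removes the six silyl groups, and the phenoxide para to C2 on ring C expels the carbonate oxygen from C2 by 1,6-elimination, which opens the eight-membered ring to para-quinone methide 18 and leaves on O1 an aryl carbonate anion that loses CO2. The O1 phenoxide then adds to the exocyclic methide carbon C2 (oxa-1,6-addition), so the eight-membered benzotrioxocinone contracts to the six-membered dioxane ring with CO2 as the only extruded fragment. The closest known reaction types are the fluoride-triggered self-immolative fragmentation of para-silyloxybenzyl carbonates, the conjugate addition of phenoxides to para-quinone methides, and the decarboxylative ring contraction of cyclic carbonates to cyclic ethers. Ring B closes in the 6-exo-trig mode. The new C2 centre is set trans to the untouched C3 centre through a chair-like transition state with both aryl groups equatorial, and because the addition is reversible under the basic conditions the trans (2R,3R) isomer is also the thermodynamic sink, so either C4 epimer of 17 converges. The step needs O- over C-attack and ring closure over intermolecular capture or tautomerisation of 18 to an enol ether; the nucleophile is released inside the same molecule five atoms from the electrophile, and the reaction is run dilute and degassed.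

Compound list
1 | 3',4'-dihydroxyacetophenone | CC(=O)c1ccc(O)c(O)c1 | starting material
2 | 1-[3,4-bis(TIPSO)phenyl]ethanone | CC(=O)c1ccc(O[Si](C(C)C)(C(C)C)C(C)C)c(O[Si](C(C)C)(C(C)C)C(C)C)c1 | intermediate
3 | 5-bromobenzene-1,3-diol | Oc1cc(O)cc(Br)c1 | starting material
4 | 1-bromo-3,5-bis(TIPSO)benzene | Brc1cc(O[Si](C(C)C)(C(C)C)C(C)C)cc(O[Si](C(C)C)(C(C)C)C(C)C)c1 | intermediate
5 | 1-[3,4-bis(TIPSO)phenyl]-2-[3,5-bis(TIPSO)phenyl]ethanone | O=C(Cc1cc(O[Si](C(C)C)(C(C)C)C(C)C)cc(O[Si](C(C)C)(C(C)C)C(C)C)c1)c1ccc(O[Si](C(C)C)(C(C)C)C(C)C)c(O[Si](C(C)C)(C(C)C)C(C)C)c1 | intermediate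
6 | lithium enolate of 5 (not isolated) | [Li+].[O-]C(=Cc1cc(O[Si](C(C)C)(C(C)C)C(C)C)cc(O[Si](C(C)C)(C(C)C)C(C)C)c1)c1ccc(O[Si](C(C)C)(C(C)C)C(C)C)c(O[Si](C(C)C)(C(C)C)C(C)C)c1 | intermediate
7 | rac-2-bromo-1-[3,4-bis(TIPSO)phenyl]-2-[3,5-bis(TIPSO)phenyl]ethanone | O=C(C(Br)c1cc(O[Si](C(C)C)(C(C)C)C(C)C)cc(O[Si](C(C)C)(C(C)C)C(C)C)c1)c1ccc(O[Si](C(C)C)(C(C)C)C(C)C)c(O[Si](C(C)C)(C(C)C)C(C)C)c1 | intermediate
8 | 3,4-dihydroxybenzaldehyde | O=Cc1ccc(O)c(O)c1 | starting material
9 | rac-4-{2-[3,4-bis(TIPSO)phenyl]-1-[3,5-bis(TIPSO)phenyl]-2-oxoethoxy}-3-hydroxybenzaldehyde | O=Cc1ccc(OC(C(=O)c2ccc(O[Si](C(C)C)(C(C)C)C(C)C)c(O[Si](C(C)C)(C(C)C)C(C)C)c2)c2cc(O[Si](C(C)C)(C(C)C)C(C)C)cc(O[Si](C(C)C)(C(C)C)C(C)C)c2)c(O)c1 | intermediate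
10 | 3,5-dihydroxybenzaldehyde | O=Cc1cc(O)cc(O)c1 | starting material
11 | 3,5-bis(TIPSO)benzaldehyde | O=Cc1cc(O[Si](C(C)C)(C(C)C)C(C)C)cc(O[Si](C(C)C)(C(C)C)C(C)C)c1 | intermediate
12 | [3,5-bis(TIPSO)phenyl]methanol | OCc1cc(O[Si](C(C)C)(C(C)C)C(C)C)cc(O[Si](C(C)C)(C(C)C)C(C)C)c1 | intermediate
13 | diethyl [3,5-bis(TIPSO)benzyl]phosphonate | CCOP(=O)(Cc1cc(O[Si](C(C)C)(C(C)C)C(C)C)cc(O[Si](C(C)C)(C(C)C)C(C)C)c1)OCC | intermediate
14 | rac-1-[3,4-bis(TIPSO)phenyl]-2-[3,5-bis(TIPSO)phenyl]-2-{4-[(E)-2-(3,5-bis(TIPSO)phenyl)ethenyl]-2-hydroxyphenoxy}ethanone | O=C(C(Oc1ccc(/C=C/c2cc(O[Si](C(C)C)(C(C)C)C(C)C)cc(O[Si](C(C)C)(C(C)C)C(C)C)c2)cc1O)c1cc(O[Si](C(C)C)(C(C)C)C(C)C)cc(O[Si](C(C)C)(C(C)C)C(C)C)c1)c1ccc(O[Si](C(C)C)(C(C)C)C(C)C)c(O[Si](C(C)C)(C(C)C)C(C)C)c1 | intermediate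
15 | (1R,2R)-1-[3,4-bis(TIPSO)phenyl]-2-[3,5-bis(TIPSO)phenyl]-2-{4-[(E)-2-(3,5-bis(TIPSO)phenyl)ethenyl]-2-hydroxyphenoxy}ethanol | O[C@H](c1ccc(O[Si](C(C)C)(C(C)C)C(C)C)c(O[Si](C(C)C)(C(C)C)C(C)C)c1)[C@H](Oc1ccc(/C=C/c2cc(O[Si](C(C)C)(C(C)C)C(C)C)cc(O[Si](C(C)C)(C(C)C)C(C)C)c2)cc1O)c1cc(O[Si](C(C)C)(C(C)C)C(C)C)cc(O[Si](C(C)C)(C(C)C)C(C)C)c1 | intermediate
16 | 5-[(E)-2-(3,5-bis(TIPSO)phenyl)ethenyl]-2-{(1R,2R)-2-[3,4-bis(TIPSO)phenyl]-1-[3,5-bis(TIPSO)phenyl]-2-hydroxyethoxy}phenyl imidazole-1-carboxylate (not isolated) | O[C@H](c1ccc(O[Si](C(C)C)(C(C)C)C(C)C)c(O[Si](C(C)C)(C(C)C)C(C)C)c1)[C@H](Oc1ccc(/C=C/c2cc(O[Si](C(C)C)(C(C)C)C(C)C)cc(O[Si](C(C)C)(C(C)C)C(C)C)c2)cc1OC(=O)n1ccnc1)c1cc(O[Si](C(C)C)(C(C)C)C(C)C)cc(O[Si](C(C)C)(C(C)C)C(C)C)c1 | intermediate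
17 | (4R,5R)-4-[3,4-bis(TIPSO)phenyl]-5-[3,5-bis(TIPSO)phenyl]-9-{(E)-2-[3,5-bis(TIPSO)phenyl]ethenyl}-4,5-dihydro-2H-1,3,6-benzotrioxocin-2-one (eight-membered cyclic carbonate) | O=C1O[C@H](c2ccc(O[Si](C(C)C)(C(C)C)C(C)C)c(O[Si](C(C)C)(C(C)C)C(C)C)c2)[C@@H](c2cc(O[Si](C(C)C)(C(C)C)C(C)C)cc(O[Si](C(C)C)(C(C)C)C(C)C)c2)Oc2ccc(/C=C/c3cc(O[Si](C(C)C)(C(C)C)C(C)C)cc(O[Si](C(C)C)(C(C)C)C(C)C)c3)cc2O1 | intermediate
18 | 4-{(2S)-2-(3,5-dihydroxyphenyl)-2-[4-((E)-2-(3,5-dihydroxyphenyl)ethenyl)-2-hydroxyphenoxy]ethylidene}-2-hydroxycyclohexa-2,5-dien-1-one (para-quinone methide, not isolated; same spatial arrangement at the ether carbon as in 17, the descriptor changes only through the priority rules) | O=C1C=CC(=C[C@@H](c2cc(O)cc(O)c2)Oc2ccc(/C=C/c3cc(O)cc(O)c3)cc2O)C=C1O | intermediate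
19 | cassigarol E, (2R,3R)-2-(3,4-dihydroxyphenyl)-3-(3,5-dihydroxyphenyl)-7-[(E)-2-(3,5-dihydroxyphenyl)ethenyl]-2,3-dihydro-1,4-benzodioxine (locants of the overview) | Oc1cc(O)cc(/C=C/c2ccc3c(c2)O[C@H](c2ccc(O)c(O)c2)[C@@H](c2cc(O)cc(O)c2)O3)c1 | target

Total step count: 12. Longest linear sequence: 8 steps (steps 1, 3, 4, 5, 9, 10, 11, 12).

Steps most likely to fail

Step 12 (key step). The carbonate may be cleaved by fluoride or adventitious hydroxide before the ring C phenoxide is unmasked, which leaves a benzylic alcohol that cannot depart under base. The quinone methide may also lose the proton on C3 to give an enol ether, or the polyphenoxide may be oxidised by air. Fallback: the ring contraction is run before deprotection by cationic instead of anionic ionisation. Setting out from 17, Sc(OTf)3 (5 mol%) in CH2Cl2 at −20 °C should ionise the benzylic C–O bond (ring C silyloxy groups as donors). The aryl carbonate of the ion pair loses CO2 and the phenol recloses, reversibly and therefore trans, to the hexakis(triisopropylsilyl) ether of cassigarol E F1. Desilylation of F1 with Bu4NF buffered with AcOH in THF at 0 °C comes back to the route at 19.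

Step 11. Intermolecular carbonate formation (oligomerisation) may outrun closure of the eight-membered ring. Fallback: the tether is changed to sulfur. Setting out from 15, SOCl2 and Et3N in CH2Cl2 at −40 °C should give the eight-membered cyclic sulfite F2, which closes more readily than a carbonate because the S–O bonds are longer and no planar ester geometry is required. F2 is submitted to the fluoride conditions of step 12, where the 1,6-elimination releases an aryl sulfite anion that loses SO2 in place of CO2. The sequence comes back to the route at 19.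

Step 10. Racemisation of the α-centre may be too slow relative to reduction, or the catalyst may discriminate poorly between the two ketone enantiomers; either would erode the enantiomeric purity at the later C3. Fallback: the resolution is done by separation instead of in situ equilibration. Setting out from 14, transfer hydrogenation with the same catalyst is run to full conversion without relying on racemisation, so that catalyst control at the carbinol carbon turns the racemate into 15 and its diastereomer (1R,2S)-1-[3,4-bis(TIPSO)phenyl]-2-[3,5-bis(TIPSO)phenyl]-2-{4-[(E)-2-(3,5-bis(TIPSO)phenyl)ethenyl]-2-hydroxyphenoxy}ethanol F3. The two are separated by chromatography. F3 is oxidised back to 14 with the periodinane DMP in CH2Cl2 and recycled, and the route is rejoined at 15.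

Further compounds
F1 | step 12 | (2R,3R)-2-[3,4-bis(TIPSO)phenyl]-3-[3,5-bis(TIPSO)phenyl]-7-{(E)-2-[3,5-bis(TIPSO)phenyl]ethenyl}-2,3-dihydro-1,4-benzodioxine (hexakis(triisopropylsilyl) ether of cassigarol E) | CC(C)[Si](Oc1cc(O[Si](C(C)C)(C(C)C)C(C)C)cc(/C=C/c2ccc3c(c2)O[C@H](c2ccc(O[Si](C(C)C)(C(C)C)C(C)C)c(O[Si](C(C)C)(C(C)C)C(C)C)c2)[C@@H](c2cc(O[Si](C(C)C)(C(C)C)C(C)C)cc(O[Si](C(C)C)(C(C)C)C(C)C)c2)O3)c1)(C(C)C)C(C)C
F2 | step 11 | (4R,5R)-4-[3,4-bis(TIPSO)phenyl]-5-[3,5-bis(TIPSO)phenyl]-9-{(E)-2-[3,5-bis(TIPSO)phenyl]ethenyl}-4,5-dihydro-1,3,6,2-benzotrioxathiocine 2-oxide (eight-membered cyclic sulfite, sulfur configuration not defined) | O=S1O[C@H](c2ccc(O[Si](C(C)C)(C(C)C)C(C)C)c(O[Si](C(C)C)(C(C)C)C(C)C)c2)[C@@H](c2cc(O[Si](C(C)C)(C(C)C)C(C)C)cc(O[Si](C(C)C)(C(C)C)C(C)C)c2)Oc2ccc(/C=C/c3cc(O[Si](C(C)C)(C(C)C)C(C)C)cc(O[Si](C(C)C)(C(C)C)C(C)C)c3)cc2O1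
F3 | step 10 | (1R,2S)-1-[3,4-bis(TIPSO)phenyl]-2-[3,5-bis(TIPSO)phenyl]-2-{4-[(E)-2-(3,5-bis(TIPSO)phenyl)ethenyl]-2-hydroxyphenoxy}ethanol | O[C@H](c1ccc(O[Si](C(C)C)(C(C)C)C(C)C)c(O[Si](C(C)C)(C(C)C)C(C)C)c1)[C@@H](Oc1ccc(/C=C/c2cc(O[Si](C(C)C)(C(C)C)C(C)C)cc(O[Si](C(C)C)(C(C)C)C(C)C)c2)cc1O)c1cc(O[Si](C(C)C)(C(C)C)C(C)C)cc(O[Si](C(C)C)(C(C)C)C(C)C)c1
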